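**Retrosynthetic overview**

- The target is (−)-epicatechin (EC) and (−)-epigallocatechin (EGC) joined by one biaryl bond, from C6' of ring B of the EC half to C2' of ring B of the EGC half. This bond is the only skeletal disconnection and is made directly from two C–H positions.
- Enabling feature: ring B of the EC half is a 3',4'-catechol whose o-quinone has C6' (para to O3') as its only free enone β-carbon. Ring B of the EGC half is a locally symmetric 3',4',5'-trioxygenated ring whose equivalent C2'/C6' lie ortho and para to O3'/O5'. The oxygen pattern of the target thus already encodes an electrophile/nucleophile pair.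
- Precursors: the o-quinone of 3,5,7-tri-O-benzyl-6,8-dibromo-EC and hexa-O-benzyl-6,8-dibromo-EGC. Bromine at C6/C8 blocks the otherwise more nucleophilic rings A, and the benzyl ethers shut off phenol redox chemistry.
- No ring of the target is built: rings A, B and C of both halves and all four stereocentres (2R,3R in each half) come from the two commercial flavan-3-ols. The only ring formed is the temporary 1,3-dioxole on ring B of the EC half (closed in step 1, opened in step 4). One final hydrogenolysis removes nine benzyl groups and four bromines.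

Key step: step 7

Assumption: the SMILES fixes the four stereocentres but not the sense of the tri-ortho-substituted biaryl axis, so the route controls the stereocentres only and atropisomers of 10 or 11, if they do not interconvert, would be separated by chromatography.

**Route**

Step 1
Reactants: 1 (−)-epicatechin
Product: 2 3',4'-O-diphenylmethylene-(−)-epicatechin
Conditions: Ph2CCl2 (1.3 equiv), K2CO3 (2.5 equiv), MeCN, rt, argon
Reagents that add atoms: dichlorodiphenylmethane, ClC(Cl)(c1ccccc1)c1ccccc1
Why: Catechol ketalisation, in which only the adjacent 3',4'-hydroxyls of ring B can close the five-membered 1,3-benzodioxole while the ring A phenols and the 3-OH give at most labile open adducts that revert on work-up, and no stereocentre is touched.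

Step 2
Reactants: 2 3',4'-O-diphenylmethylene-(−)-epicatechin
Product: 3 3,5,7-tri-O-benzyl-3',4'-O-diphenylmethylene-(−)-epicatechin
Conditions: NaH (3.3 equiv), BnBr (3.5 equiv), n-Bu4NI (cat.), DMF, 0 °C → rt
Reagents that add atoms: benzyl bromide, BrCc1ccccc1
Why: Williamson etherification of the two ring A phenols and the 3-OH, safe for C2 because ring B has no free 4'-OH and base therefore cannot open ring C through a quinone methide.

Step 3
Reactants: 3 3,5,7-tri-O-benzyl-3',4'-O-diphenylmethylene-(−)-epicatechin
Product: 4 6,8-dibromo-3,5,7-tri-O-benzyl-3',4'-O-diphenylmethylene-(−)-epicatechin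
Conditions: NBS (2.05 equiv), CH2Cl2, −40 → 0 °C, dark
Reagents that add atoms: N-bromosuccinimide, O=C1CCC(=O)N1Br
Why: Electrophilic aromatic bromination, in which the phloroglucinol-type ring A is far more electron-rich than ring B, so two equivalents of NBS should fill C6 and C8 before C6' is touched and thereby block ring A as a nucleophile for step 7.

Step 4
Reactants: 4 6,8-dibromo-3,5,7-tri-O-benzyl-3',4'-O-diphenylmethylene-(−)-epicatechin
Product: 5 3,5,7-tri-O-benzyl-6,8-dibromo-(−)-epicatechin
Conditions: AcOH/THF/H2O (4:2:1), 70 °C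
Reagents that add atoms: none
Why: Acid-catalysed ketal hydrolysis through a diphenyl(aryloxy)carbenium ion that water converts into benzophenone and the free catechol, under conditions that leave benzyl ethers, aryl bromides and the cis-2,3 stereocentres intact.

Step 5
Reactants: 6 (−)-epigallocatechin
Product: 7 3,5,7,3',4',5'-hexa-O-benzyl-(−)-epigallocatechin
Conditions: NaH (6.6 equiv), BnBr (7 equiv), n-Bu4NI (cat.), degassed DMF, −10 °C → rt, argon
Reagents that add atoms: benzyl bromide, BrCc1ccccc1
Why: Exhaustive Williamson etherification of five phenols and the 3-OH, run under strict exclusion of air so that the pyrogallol anion is alkylated before it can autoxidise, with no stereocentre involved.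

Step 6
Reactants: 7 3,5,7,3',4',5'-hexa-O-benzyl-(−)-epigallocatechin
Product: 8 6,8-dibromo-3,5,7,3',4',5'-hexa-O-benzyl-(−)-epigallocatechin
Conditions: NBS (2.05 equiv), CH2Cl2, −40 → 0 °C, dark
Reagents that add atoms: N-bromosuccinimide, O=C1CCC(=O)N1Br
Why: Electrophilic aromatic bromination that should take C6 and C8 of ring A ahead of C2' of ring B, leaving the two equivalent ring B carbons as the only nucleophilic arene C–H positions.

Step 7
Reactants: 5 3,5,7-tri-O-benzyl-6,8-dibromo-(−)-epicatechin; 8 6,8-dibromo-3,5,7,3',4',5'-hexa-O-benzyl-(−)-epigallocatechin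
Product: 10 nona-O-benzyl-tetrabromo-degalloyl theasinensin F, via o-quinone 9 (not isolated)
Conditions: (a) 5, Ag2O (3 equiv), Na2SO4, CH2Cl2, 0 °C, dark, filtration under argon; (b) filtrate added over 1 h to 8 (1.5 equiv), Sc(OTf)3 (10 mol %), CH2Cl2/(CF3)2CHOH 4:1, −40 → 0 °C
Reagents that add atoms: none
Why: Proposed new method: Ag2O dehydrogenates catechol 5 to o-quinone 9 (a standard catechol oxidation), Sc(OTf)3 in (CF3)2CHOH chelates its 1,2-dicarbonyl, and the trialkoxyarene ring B of 8 adds through C2' to C6' of 9 in a Friedel–Crafts conjugate addition (an electron-transfer radical-cation path would forge the same bond), after which proton loss and enolisation return the quinone ring to a catechol, so the biaryl bond is made redox-neutrally from two unfunctionalised C–H positions. The closest known reaction types are the uncatalysed C6' arylation of flavan-3-ol o-quinones by phenolic rings (the first bond of dehydrodicatechin and benzotropolone formation) and the acid-promoted hydroarylation of p-quinones and quinone monoacetals by alkoxyarenes, and what is new is the union of a non-phenolic arene with an o-quinone on two flavan scaffolds. No ring is closed and no new stereocentre is formed, the four existing ones being spectators and the sense of the new axis being left to the substrate. The step needs site selectivity on both partners: in 9 C6' is the only unsubstituted enone β-carbon (C1' carries the chromanyl group, C2' and C5' are α-carbons), and in 8 C2' and C6' are equivalent by the local symmetry of the 3,4,5-trioxygenated ring and are the only hydrogen-bearing arene carbons ortho and para to ether oxygens, because C6 and C8 of both rings A are brominated. It also needs chemoselectivity against redox side paths, which the absence of any free phenol in 8 secures (no O-arylation, no redox exchange with 9, no benzotropolone cascade), while slow addition of 9 to excess 8 at low temperature holds back quinone dimerisation and quinone-methide tautomerism at C2.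

Step 8
Reactants: 10 nona-O-benzyl-tetrabromo-degalloyl theasinensin F
Product: 11 degalloyl theasinensin F
Conditions: H2 (3 bar), Pd(OH)2/C, NaOAc (5 equiv), THF/MeOH/H2O, rt; filtration under argon
Reagents that add atoms: none
Why: Heterogeneous Pd-catalysed hydrogenolysis should cleave all nine O-benzyl bonds and all four aryl C–Br bonds in one operation, with NaOAc buffering the HBr so that neither acid-induced opening of ring C nor base-induced C2 epimerisation or autoxidation of the free polyphenol sets in.

**Compound list**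

1 | (−)-epicatechin, (2R,3R)-2-(3,4-dihydroxyphenyl)chromane-3,5,7-triol | Oc1cc(O)c2c(c1)O[C@H](c1ccc(O)c(O)c1)[C@H](O)C2 | starting material
2 | 3',4'-O-diphenylmethylene-(−)-epicatechin, (2R,3R)-2-(2,2-diphenyl-1,3-benzodioxol-5-yl)chromane-3,5,7-triol | Oc1cc(O)c2c(c1)O[C@H](c1ccc3OC(c4ccccc4)(c4ccccc4)Oc3c1)[C@H](O)C2 | intermediate
3 | 3,5,7-tri-O-benzyl-3',4'-O-diphenylmethylene-(−)-epicatechin, (2R,3R)-3,5,7-tris(benzyloxy)-2-(2,2-diphenyl-1,3-benzodioxol-5-yl)chromane | O(Cc1ccccc1)c1cc(OCc3ccccc3)c2c(c1)O[C@H](c1ccc3OC(c4ccccc4)(c4ccccc4)Oc3c1)[C@H](OCc1ccccc1)C2 | intermediate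
4 | 6,8-dibromo-3,5,7-tri-O-benzyl-3',4'-O-diphenylmethylene-(−)-epicatechin (2R,3R) | O(Cc1ccccc1)c1c(Br)c(OCc3ccccc3)c2c(c1Br)O[C@H](c1ccc3OC(c4ccccc4)(c4ccccc4)Oc3c1)[C@H](OCc1ccccc1)C2 | intermediate
5 | 3,5,7-tri-O-benzyl-6,8-dibromo-(−)-epicatechin, (2R,3R)-3,5,7-tris(benzyloxy)-6,8-dibromo-2-(3,4-dihydroxyphenyl)chromane | O(Cc1ccccc1)c1c(Br)c(OCc3ccccc3)c2c(c1Br)O[C@H](c1ccc(O)c(O)c1)[C@H](OCc1ccccc1)C2 | intermediate
6 | (−)-epigallocatechin, (2R,3R)-2-(3,4,5-trihydroxyphenyl)chromane-3,5,7-triol | Oc1cc(O)c2c(c1)O[C@H](c1cc(O)c(O)c(O)c1)[C@H](O)C2 | starting material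
7 | 3,5,7,3',4',5'-hexa-O-benzyl-(−)-epigallocatechin, (2R,3R)-3,5,7-tris(benzyloxy)-2-[3,4,5-tris(benzyloxy)phenyl]chromane | O(Cc1ccccc1)c1cc(OCc3ccccc3)c2c(c1)O[C@H](c1cc(OCc3ccccc3)c(OCc3ccccc3)c(OCc3ccccc3)c1)[C@H](OCc1ccccc1)C2 | intermediate
8 | 6,8-dibromo-3,5,7,3',4',5'-hexa-O-benzyl-(−)-epigallocatechin (2R,3R) | O(Cc1ccccc1)c1c(Br)c(OCc3ccccc3)c2c(c1Br)O[C@H](c1cc(OCc3ccccc3)c(OCc3ccccc3)c(OCc3ccccc3)c1)[C@H](OCc1ccccc1)C2 | intermediate
9 | o-quinone of 5, 4-[(2R,3R)-3,5,7-tris(benzyloxy)-6,8-dibromochroman-2-yl]cyclohexa-3,5-diene-1,2-dione | O(Cc1ccccc1)c1c(Br)c(OCc3ccccc3)c2c(c1Br)O[C@H](C1=CC(=O)C(=O)C=C1)[C@H](OCc1ccccc1)C2 | intermediate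
10 | nona-O-benzyl-tetrabromo-degalloyl theasinensin F: ring B C6' of the 3,5,7-tri-O-benzyl-6,8-dibromo-epicatechin half bonded to ring B C2' of the 3,5,7,3',4',5'-hexa-O-benzyl-6,8-dibromo-epigallocatechin half; 3',4'-OH of the epicatechin half free; 2R,3R in both halves | O(Cc1ccccc1)c1c(Br)c(OCc3ccccc3)c2c(c1Br)O[C@H](c1cc(O)c(O)cc1-c1c([C@H]3Oc4c(Br)c(OCc5ccccc5)c(Br)c(OCc5ccccc5)c4C[C@H]3OCc3ccccc3)cc(OCc3ccccc3)c(OCc3ccccc3)c1OCc1ccccc1)[C@H](OCc1ccccc1)C2 | intermediate
11 | degalloyl theasinensin F (2R,3R in both flavan halves) | Oc1cc(O)c2c(c1)O[C@H](c1cc(O)c(O)cc1-c1c([C@H]3Oc4cc(O)cc(O)c4C[C@H]3O)cc(O)c(O)c1O)[C@H](O)C2 | target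

**Count and risks**

Total step count: 8. Longest linear sequence: 6 steps (steps 1, 2, 3, 4, 7, 8).

Steps most likely to fail:

1. Step 7 (Proposed new method). What may go wrong: the hindered, only moderately nucleophilic trialkoxyarene may add too slowly, so that quinone self-dimerisation or tautomerisation of the quinone to its quinone methide (with loss of configuration at C2) outruns the arylation. Fallback with known chemistry, setting out from 4 and 8 and coming back at 11: electrophilic iodination of 4 (N-iodosuccinimide, cat. TFA, MeCN/CH2Cl2, 0 °C) para to O3' of the benzodioxole ring should give the 6'-iodide F1. The same iodination of 8 should give the 2'-iodide F2. Iodine–magnesium exchange on F2 (i-PrMgCl·LiCl, THF, −40 °C, faster than exchange of the hindered electron-rich bromides) and trapping with 2-isopropoxy-4,4,5,5-tetramethyl-1,3,2-dioxaborolane should give the pinacol boronate F3. Suzuki–Miyaura coupling of F1 with F3 (Pd(PPh3)4, K3PO4, DME/H2O, 85 °C), in which the C–I bond should react ahead of the doubly ortho-oxygenated C–Br bonds, should give the fully protected biaryl F4. Hydrogenolysis of F4 under the conditions of step 8 should then remove the benzyl ethers, the bromines and the diphenylmethylene ketal to give 11.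

2. Step 8. What may go wrong: incomplete hydrogenolysis of the hindered aryl bromides, over-reduction by hydrogenolytic opening of the benzylic C2–O1 bonds during the long reaction this requires, and air oxidation of the pyrogallol during work-up. Fallback, setting out from 10 and coming back at 11: bromine–lithium exchange (t-BuLi, 11 equiv, THF, −78 °C, the first two equivalents deprotonating the catechol; MeOH quench) should give the debrominated nona-benzyl ether F5. Neutral, base-free hydrogenolysis of F5 (H2, Pd(OH)2/C, THF/MeOH, rt), now a plain debenzylation, should give 11.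

3. Step 5. What may go wrong: air oxidation of the pyrogallol polyanion and competing C-benzylation of ring A before O-alkylation is complete. Fallback, setting out from 6 and coming back at 7: peracetylation (Ac2O, pyridine, rt) should give (−)-epigallocatechin hexaacetate F6, which is air-stable. One-pot deacetylation–benzylation of F6 (NaH, BnBr, DMF with a measured amount of H2O, 0 °C → rt) frees each oxygen only in the presence of excess benzyl bromide and should give 7.

**Further compounds**

F1 | step 7 | 6'-iodo derivative of 4 (iodine on ring B ortho to the chromanyl group and para to O3') | O(Cc1ccccc1)c1c(Br)c(OCc3ccccc3)c2c(c1Br)O[C@H](c1c(I)cc3OC(c4ccccc4)(c4ccccc4)Oc3c1)[C@H](OCc1ccccc1)C2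
F2 | step 7 | 2'-iodo derivative of 8 | O(Cc1ccccc1)c1c(Br)c(OCc3ccccc3)c2c(c1Br)O[C@H](c1cc(OCc3ccccc3)c(OCc3ccccc3)c(OCc3ccccc3)c1I)[C@H](OCc1ccccc1)C2
F3 | step 7 | 2'-(4,4,5,5-tetramethyl-1,3,2-dioxaborolan-2-yl) derivative of 8 | O(Cc1ccccc1)c1c(Br)c(OCc3ccccc3)c2c(c1Br)O[C@H](c1cc(OCc3ccccc3)c(OCc3ccccc3)c(OCc3ccccc3)c1B4OC(C)(C)C(C)(C)O4)[C@H](OCc1ccccc1)C2
F4 | step 7 | 3',4'-O-diphenylmethylene ketal of 10 (fully protected biaryl) | O(Cc1ccccc1)c1c(Br)c(OCc3ccccc3)c2c(c1Br)O[C@H](c1cc3OC(c4ccccc4)(c4ccccc4)Oc3cc1-c1c([C@H]3Oc4c(Br)c(OCc5ccccc5)c(Br)c(OCc5ccccc5)c4C[C@H]3OCc3ccccc3)cc(OCc3ccccc3)c(OCc3ccccc3)c1OCc1ccccc1)[C@H](OCc1ccccc1)C2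
F5 | step 8 | debrominated 10 (nona-O-benzyl degalloyl theasinensin F with free 3',4'-catechol) | O(Cc1ccccc1)c1cc(OCc3ccccc3)c2c(c1)O[C@H](c1cc(O)c(O)cc1-c1c([C@H]3Oc4cc(OCc5ccccc5)cc(OCc5ccccc5)c4C[C@H]3OCc3ccccc3)cc(OCc3ccccc3)c(OCc3ccccc3)c1OCc1ccccc1)[C@H](OCc1ccccc1)C2
F6 | step 5 | (−)-epigallocatechin hexaacetate | CC(=O)Oc1cc(OC(C)=O)c2c(c1)O[C@H](c1cc(OC(C)=O)c(OC(C)=O)c(OC(C)=O)c1)[C@H](OC(C)=O)C2
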